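Amounts were where I began, and I counted the starting material and what came of it as fractions of its charge.

common to all: starting material 0.080 M; free catalyst 0.55 mM; added ligand 1.6 mM
- north: second substrate 0.040 M; coupling partner 0.24 M; temperature 5 °C; run made earlier
- ochre: second substrate 0.0800 M; coupling partner 0.240 M; temperature 5 °C; time 2.5 h
- red: second substrate 0.0800 M; coupling partner 0.240 M; temperature 65 °C; time 2.5 h
- amber: second substrate 0.0800 M; coupling partner 0.240 M; temperature 35 °C; time 2.5 h
- teal: second substrate 0.0800 M; coupling partner 0.240 M; at 5 °C until 30 min, from then on at 65 °C; time 2.5 h

* the flask with the highest amount of target, in percent of the starting material charged ("all alike" if they lie within 1.5 percentage points) (ochre / red / amber / teal / all alike)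
* final target, as a percentage of the starting material charged, in ochre
* final target, as a percentage of the starting material charged, in red
* final target, as a percentage of the starting material charged, in amber
* final target, as a percentage of the starting material charged, in teal

- in percentages every species weighs as the starting material in it: one homo dimer counts as two
- the numbers in the tables scatter by 1 percentage point (one standard deviation)
- what may be going on: starting material + free catalyst <-> catalyst intermediate A; coupling partner + catalyst intermediate A -> free catalyst + target; second substrate + free catalyst <-> catalyst intermediate B; coupling partner + catalyst intermediate B -> free catalyst + second product; free catalyst + added ligand <-> idle complex; target <-> isomer of the product; 2 starting material -> homo dimer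
- the earlier runs do not show what temperature does; that part of a forecast is a guess

In ochre, red, amber and teal the coupling partner, at 0.240 M, stood above starting material and second substrate together, so starting material was the limiting reagent for target. Its balance read: charge = left + catalyst intermediate A + target + isomer of the product + homo dimer. I wanted to know how quickly the target term could fill, and the north run held one column on that.

north run (percent of the starting material charged): time / min: target / % = 0.833: 0; 2.50: 1.9; 4.00: 3.7; 6.00: 5.9; 10.0: 6.2; 12.0: 8.8; 15.0: 10.4

(each reading ± 1 percentage point)

The first row, 0 % at 0.833 min, lay inside the scatter, so I read no delay from it. The rows at 6.00 min and 10.0 min differed by 0.3 percentage points, which I took for scatter too. I therefore used the last row, 10.4 % at 15.0 min, and dividing time by fraction gave 144 min: the catalytic emptying time, the time in which target, at the north pace, would have taken up the whole charge. The row above it gave a reading of 136 min.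

I took the pace to be proportional to what was left, which removes the same fraction in each equal time, so the untouched part after a time t is exp(−t/emptying time). In ochre, at 5 °C, the run lasted 1.04 emptying times. I therefore expected 35.3 % of the starting material left and 64.7 % as target with its isomer, supposing that the north pace held with the second substrate doubled and that no homo dimer formed. For teal the same reckoning banked 18.8 % in the 30 min at 5 °C. The north run showed nothing about temperature, so I put no number on red, amber or the hot stretch of teal.

The forecast put amber first, with 45 % for ochre, 45 % for red, 62 % for amber and 47 % for teal, and it said “All temperature effects here are guesses”.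

The flasks gave 42.4 % in ochre, 26.2 % in red, 23.8 % in amber and 34.9 % in teal, so ochre held the most target.

    starting material + free catalyst ⇌ catalyst intermediate A (K = 32.0 M⁻¹, k = 2.20 M⁻¹ s⁻¹, Ea = 35.0 kJ mol⁻¹, ΔH = 15.0 kJ mol⁻¹)
    coupling partner + catalyst intermediate A → free catalyst + target (k = 13.0 M⁻¹ s⁻¹, Ea = 55.0 kJ mol⁻¹)
    second substrate + free catalyst ⇌ catalyst intermediate B (K = 6.50 M⁻¹, k = 0.970 M⁻¹ s⁻¹, Ea = 59.0 kJ mol⁻¹, ΔH = −8.00 kJ mol⁻¹)
    coupling partner + catalyst intermediate B → free catalyst + second product (k = 0.170 M⁻¹ s⁻¹, Ea = 69.0 kJ mol⁻¹)
    free catalyst + added ligand ⇌ idle complex, settled at all times (K = 620 M⁻¹, ΔH = 14.0 kJ mol⁻¹)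
    target ⇌ isomer of the product (K = 1.00, k = 0.00100 s⁻¹, Ea = 95.0 kJ mol⁻¹, ΔH = −40.0 kJ mol⁻¹)
    2 starting material → homo dimer (k = 0.00900 M⁻¹ s⁻¹, Ea = 53.0 kJ mol⁻¹)
    (constants at 35 °C)

Ochre kept 18.8 % of its starting material, less than my 35.3 %, and held 34.3 % as homo dimer, while target with isomer came to 47.0 %. The neighbouring flask was teal with 0.140 mM of free catalyst, a quarter of teal's amount. Scaling the emptying time inversely with the catalyst charged gave 567 min, and so a reckoned 5.16 % banked in the cold stage, against my 18.8 % for teal. That neighbouring flask ended with 13.0 % target, 0.372 of teal's amount, and 3.25 % isomer of the product, while its homo dimer stood at 83.5 % against 56.3 % in teal.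

The readings are simulated for an exercise; noise was put on by code.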